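**Strategy.** Both aryl-bearing sp3 carbons of the target sit β to a carbonyl: the chain CH2 attached to the 4-methoxyphenyl ring (β to the C8 ketone) and C4 of the chromanone ring attached to phenyl (β to the lactone C2=O). The precursor is therefore an achiral bis-acceptor, 8-acryloyl-5,7-bis(benzyloxy)coumarin. In one flask an (S)-SEGPHOS–rhodium catalyst first joins 4-methoxyphenylboronic acid to the vinyl ketone terminus, forming the anisyl–CH2 bond, and then adds phenylboronic acid to the coumarin C3=C4 bond, setting the single (S) stereocentre. Hydrogenolysis of the benzyl ethers finishes the synthesis.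

Key step: step 4

Remark: compound 1 is taken as a catalogue compound; if it is out of stock it is one step from 2,4,6-trihydroxyacetophenone (BnBr, K2CO3), the chelated OH staying free.

**Step 1**
Reactants: 1 1-[2,4-bis(benzyloxy)-6-hydroxyphenyl]ethan-1-one
Product: 3 3-acetyl-4,6-bis(benzyloxy)-2-hydroxybenzaldehyde, via salicyl alcohol 2 (not isolated)
Conditions: MgCl2, Et3N, (CH2O)n, MeCN, reflux; then 1 M HCl
Reagents that add atoms: paraformaldehyde (reacts as formaldehyde), C=O
Why: Casnati–Skattebøl ortho-formylation, in which the magnesium phenoxide delivers formaldehyde only to the free carbon ortho to the single unprotected OH (the other ortho position bears the acetyl group) and the salicyl alcoholate is oxidised by a second formaldehyde in an Oppenauer-type hydride transfer, so that the future O1/C4a pair and hence the 8-acyl pattern is fixed regiospecifically.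

**Step 2**
Reactants: 3 3-acetyl-4,6-bis(benzyloxy)-2-hydroxybenzaldehyde
Product: 5 8-acetyl-5,7-bis(benzyloxy)-2H-chromen-2-one, via Z-cinnamate ester 4 (not isolated)
Conditions: Ph3P=CHCO2Et, PhNEt2, 210 °C
Reagents that add atoms: ethyl (triphenylphosphoranylidene)acetate, CCOC(=O)C=P(c1ccccc1)(c1ccccc1)c1ccccc1
Why: Wittig olefination of the aldehyde by the stabilised ylide (the chelated, di-ortho-substituted methyl ketone is inert to it), followed at this temperature by E/Z equilibration and lactonisation of the Z-ester onto the adjacent phenol with loss of ethanol, the standard salicylaldehyde-to-coumarin annulation.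

**Step 3**
Reactants: 5 8-acetyl-5,7-bis(benzyloxy)-2H-chromen-2-one
Product: 7 8-acryloyl-5,7-bis(benzyloxy)-2H-chromen-2-one, via Mannich base 6 (not isolated)
Conditions: (CH2O)n, i-Pr2NH2+ CF3CO2−, TFA (cat.), BHT, THF, reflux
Reagents that add atoms: paraformaldehyde (reacts as formaldehyde), C=O
Why: Mannich-type α-methylenation, in which the enol of the acetyl group (the only enolisable carbonyl, as the coumarin has no α-hydrogen) adds to the iminium ion from formaldehyde and the secondary ammonium salt and the bulky diisopropylamino group is then lost by E1cB elimination to give the aryl vinyl ketone.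

**Step 4**
Reactants: 7 8-acryloyl-5,7-bis(benzyloxy)-2H-chromen-2-one; 8 4-methoxyphenylboronic acid; 9 phenylboronic acid
Product: 11 (4S)-5,7-bis(benzyloxy)-8-[3-(4-methoxyphenyl)propanoyl]-4-phenyl-3,4-dihydro-2H-chromen-2-one, via mono-arylated coumarin 10 (not isolated)
Conditions: [Rh(OH)((S)-segphos)]2 (5 mol% Rh), dioxane/H2O 10:1; 8 (1.05 equiv), 25 °C; then 9 (5 equiv), 60 °C
Reagents that add atoms: none
Why: Transmetalation of 8 to the hydroxo-rhodium(I) complex gives an anisyl–Rh species that carbometalates the unhindered terminal C=C of the aryl vinyl ketone (aryl to the CH2 terminus), and protonation of the oxa-π-allyl rhodium by water forms the anisyl–CH2 bond of 10; once 7 is consumed, the same catalyst transmetalates with 9 at 60 °C, adds phenyl to C4 of the coumarin, and protonation of the C3 rhodium enolate gives 11. The closest known reaction type is the Hayashi–Miyaura 1,4-addition of arylboronic acids to enones and to coumarins, run here as two consecutive additions under one catalyst. No ring is closed; both additions are intermolecular. The only new stereocentre, C4, is set in the enantio-determining carborhodation under ligand control: (S)-SEGPHOS is expected to deliver phenyl to the Re face of C4, which corresponds to (S) (the mirror image of the (R)-ligand to (R)-4-arylchroman-2-one sense of simple coumarins), while C3 and the chain carbons are not stereogenic. The step needs chemoselectivity (anisyl only at the enone terminus, phenyl only at C4), which is secured by the large rate gap between the terminal enone (reacts at 25 °C with a near-stoichiometric charge of 8) and the electron-rich, peri-substituted β-carbon of the coumarin (needs 60 °C and excess 9), and by adding 9 only after 7 has gone. Base-free aqueous dioxane should keep the lactone closed.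

**Step 5**
Reactants: 11 (4S)-5,7-bis(benzyloxy)-8-[3-(4-methoxyphenyl)propanoyl]-4-phenyl-3,4-dihydro-2H-chromen-2-one
Product: 12 (4S)-5,7-dihydroxy-8-[3-(4-methoxyphenyl)propanoyl]-4-phenyl-3,4-dihydro-2H-chromen-2-one
Conditions: H2 (1 atm), 10% Pd/C, EtOAc, rt
Reagents that add atoms: none
Why: Catalytic hydrogenolysis of the two aryl benzyl ethers under neutral aprotic conditions, which should leave the hindered hydrogen-bonded aryl ketone, the lactone, the anisole ether and the C4 diarylmethine stereocentre untouched and avoid acid- or base-induced migration of the lactone to the 5-OH.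

**Compound list**
1 | 1-[2,4-bis(benzyloxy)-6-hydroxyphenyl]ethan-1-one | CC(=O)c1c(O)cc(OCc2ccccc2)cc1OCc1ccccc1 | starting material
2 | 1-[4,6-bis(benzyloxy)-2-hydroxy-3-(hydroxymethyl)phenyl]ethan-1-one (formed in the flask of step 1) | CC(=O)c1c(O)c(CO)c(OCc2ccccc2)cc1OCc1ccccc1 | intermediate
3 | 3-acetyl-4,6-bis(benzyloxy)-2-hydroxybenzaldehyde | CC(=O)c1c(O)c(C=O)c(OCc2ccccc2)cc1OCc1ccccc1 | intermediate
4 | ethyl (2Z)-3-[3-acetyl-4,6-bis(benzyloxy)-2-hydroxyphenyl]prop-2-enoate (formed in the flask of step 2) | CCOC(=O)/C=C\c1c(O)c(C(C)=O)c(OCc2ccccc2)cc1OCc1ccccc1 | intermediate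
5 | 8-acetyl-5,7-bis(benzyloxy)-2H-chromen-2-one | CC(=O)c1c(OCc2ccccc2)cc(OCc2ccccc2)c2ccc(=O)oc12 | intermediate
6 | 5,7-bis(benzyloxy)-8-[3-(diisopropylamino)propanoyl]-2H-chromen-2-one (formed in the flask of step 3) | CC(C)N(CCC(=O)c1c(OCc2ccccc2)cc(OCc2ccccc2)c2ccc(=O)oc12)C(C)C | intermediate
7 | 8-acryloyl-5,7-bis(benzyloxy)-2H-chromen-2-one | C=CC(=O)c1c(OCc2ccccc2)cc(OCc2ccccc2)c2ccc(=O)oc12 | intermediate
8 | 4-methoxyphenylboronic acid | COc1ccc(B(O)O)cc1 | starting material
9 | phenylboronic acid | OB(O)c1ccccc1 | starting material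
10 | 5,7-bis(benzyloxy)-8-[3-(4-methoxyphenyl)propanoyl]-2H-chromen-2-one (formed in the flask of step 4) | COc1ccc(CCC(=O)c2c(OCc3ccccc3)cc(OCc3ccccc3)c3ccc(=O)oc23)cc1 | intermediate
11 | (4S)-5,7-bis(benzyloxy)-8-[3-(4-methoxyphenyl)propanoyl]-4-phenyl-3,4-dihydro-2H-chromen-2-one | COc1ccc(CCC(=O)c2c(OCc3ccccc3)cc(OCc3ccccc3)c3c2OC(=O)C[C@H]3c2ccccc2)cc1 | intermediate
12 | (4S)-5,7-dihydroxy-8-[3-(4-methoxyphenyl)propanoyl]-4-phenyl-3,4-dihydro-2H-chromen-2-one | COc1ccc(CCC(=O)c2c(O)cc(O)c3c2OC(=O)C[C@H]3c2ccccc2)cc1 | target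

**Total step count:** 5
**Longest linear sequence:** 5 steps (1 to 12)

**Steps most likely to fail**

Step 4. Possible failures are aryl scrambling between the two acceptors, loss of the enone by oligomerisation before it is arylated, and stalling of the second carborhodation while the ketone chain is present. The fallback separates the two events and makes the anisyl–carbon bond by a Heck arylation.
- It sets out from 5. Rh/(S)-SEGPHOS addition of 9 to 5, which carries no second acceptor and can therefore be forced with heat and excess boronic acid, should give (4S)-8-acetyl-5,7-bis(benzyloxy)-4-phenyl-3,4-dihydro-2H-chromen-2-one F1.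
- Methylenation of F1 with paraformaldehyde and diisopropylammonium trifluoroacetate, through (4S)-5,7-bis(benzyloxy)-8-[3-(diisopropylamino)propanoyl]-4-phenyl-3,4-dihydro-2H-chromen-2-one F2 (not isolated), should give (4S)-8-acryloyl-5,7-bis(benzyloxy)-4-phenyl-3,4-dihydro-2H-chromen-2-one F3.
- Mizoroki–Heck coupling of F3 with 4-iodoanisole (Pd(OAc)2, Bu4NCl, NaHCO3, DMF, 60 °C) should give (4S)-5,7-bis(benzyloxy)-8-[(2E)-3-(4-methoxyphenyl)prop-2-enoyl]-4-phenyl-3,4-dihydro-2H-chromen-2-one F4.
- Hydrogenation of F4 under the conditions of step 5 saturates the chalcone C=C bond and removes both benzyl groups, so the fallback comes back to the route at 12.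

Step 3. Possible failures are thermal oligomerisation or hetero-Diels–Alder dimerisation of the vinyl ketone in the hot, amine-containing medium, and a second aminomethylation before elimination. The fallback builds the enone cold by an aldol/elimination sequence.
- It sets out from 5. TMSOTf/Et3N (CH2Cl2, 0 °C) should give 5,7-bis(benzyloxy)-8-[1-(trimethylsilyloxy)ethenyl]-2H-chromen-2-one F5.
- Mukaiyama aldol reaction of F5 with aqueous formaldehyde (Yb(OTf)3 cat., THF/H2O, rt) should give the storable 5,7-bis(benzyloxy)-8-(3-hydroxypropanoyl)-2H-chromen-2-one F6.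
- MsCl/Et3N (CH2Cl2, 0 °C) converts F6 into 3-[5,7-bis(benzyloxy)-2-oxo-2H-chromen-8-yl]-3-oxopropyl methanesulfonate F7 (not isolated), which eliminates in the same flask, so the fallback comes back to the route at 7 just before step 4.

Step 1. Possible failures are competing hydroxymethylation at the acetyl methyl group and stalling of the ortho-formylation because the phenoxide is held in a magnesium chelate with the acetyl carbonyl. The fallback replaces formylation/Wittig by halogenation/cross-coupling.
- It sets out from 1. Iodination with N-iodosuccinimide (cat. TFA, MeCN, 0 °C), directed ortho to the free OH, should give 1-[4,6-bis(benzyloxy)-2-hydroxy-3-iodophenyl]ethan-1-one F8.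
- Stille coupling of F8 with ethyl (Z)-3-(tributylstannyl)acrylate (Pd2(dba)3, AsPh3, CuI, DMF, 60 °C) should give the Z-ester 4 with retention of geometry; 4 lactonises in the flask, so the fallback comes back to the route at 5 and bypasses 3.

**Further compounds**
F1 | step 4 | (4S)-8-acetyl-5,7-bis(benzyloxy)-4-phenyl-3,4-dihydro-2H-chromen-2-one | CC(=O)c1c(OCc2ccccc2)cc(OCc2ccccc2)c2c1OC(=O)C[C@H]2c1ccccc1
F2 | step 4 | (4S)-5,7-bis(benzyloxy)-8-[3-(diisopropylamino)propanoyl]-4-phenyl-3,4-dihydro-2H-chromen-2-one | CC(C)N(CCC(=O)c1c(OCc2ccccc2)cc(OCc2ccccc2)c2c1OC(=O)C[C@H]2c1ccccc1)C(C)C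
F3 | step 4 | (4S)-8-acryloyl-5,7-bis(benzyloxy)-4-phenyl-3,4-dihydro-2H-chromen-2-one | C=CC(=O)c1c(OCc2ccccc2)cc(OCc2ccccc2)c2c1OC(=O)C[C@H]2c1ccccc1
F4 | step 4 | (4S)-5,7-bis(benzyloxy)-8-[(2E)-3-(4-methoxyphenyl)prop-2-enoyl]-4-phenyl-3,4-dihydro-2H-chromen-2-one | COc1ccc(/C=C/C(=O)c2c(OCc3ccccc3)cc(OCc3ccccc3)c3c2OC(=O)C[C@H]3c2ccccc2)cc1
F5 | step 3 | 5,7-bis(benzyloxy)-8-[1-(trimethylsilyloxy)ethenyl]-2H-chromen-2-one | C=C(O[Si](C)(C)C)c1c(OCc2ccccc2)cc(OCc2ccccc2)c2ccc(=O)oc12
F6 | step 3 | 5,7-bis(benzyloxy)-8-(3-hydroxypropanoyl)-2H-chromen-2-one | OCCC(=O)c1c(OCc2ccccc2)cc(OCc2ccccc2)c2ccc(=O)oc12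
F7 | step 3 | 3-[5,7-bis(benzyloxy)-2-oxo-2H-chromen-8-yl]-3-oxopropyl methanesulfonate | CS(=O)(=O)OCCC(=O)c1c(OCc2ccccc2)cc(OCc2ccccc2)c2ccc(=O)oc12
F8 | step 1 | 1-[4,6-bis(benzyloxy)-2-hydroxy-3-iodophenyl]ethan-1-one | CC(=O)c1c(O)c(I)c(OCc2ccccc2)cc1OCc1ccccc1
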